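**Easy step.** The catalyst stands on both sides of each step it enters, so I hold c(catalyst) at its charge of 0.40 mM, and the substrate falls pseudo-first-order.

| setting | elm | alder |
|---|---|---|
| substrate | 0.20 M | 0.20 M |
| catalyst | 0.40 mM | 0.40 mM |
| time | 80 s | 160 s |

    target + catalyst ⇌ isomer of the product + catalyst, rate k1*[catalyst]*[target] forward; the back reaction follows from the equilibrium constant (K1 = 0.79, k1 = 13 M⁻¹ s⁻¹)
    substrate → side product (k2 = 0.0018 s⁻¹)
    substrate + catalyst → catalyst + target (k3 = 18 M⁻¹ s⁻¹)

- which of these there is most of at the end, counted by the substrate in it, elm (side product / target / substrate / isomer of the product)
- which of these there is most of at the end, counted by the substrate in it, alder (side product / target / substrate / isomer of the product)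
- how much there is at the end of the one of these that leads, in percent of the substrate charged: elm
- how much there is at the end of the one of these that leads, in percent of the substrate charged: alder

**Loss constant.** The substrate leaves through the catalyst at 0.00720 s⁻¹ and by itself at 0.0018 s⁻¹. Their sum, the substrate's loss constant 0.00900 s⁻¹, counts lifetimes when multiplied by the time: 0.720 in elm, 1.44 in alder. So elm keeps 48.7 % of its substrate and alder 23.7 %, and 80.0 % of what leaves becomes target.

**Two extremes.** Isomerisation leaves the substrate alone, so I can bracket the target. With isomerisation frozen, the target holds 41.1 % in elm and 61.0 % in alder. With instant equilibrium, it holds 22.9 % in elm and 34.1 % in alder. Target and isomer of the product really relax at 0.0118 s⁻¹, a rate of the same size as the loss constant , so the target lies inside each bracket. In elm the substrate leads, since it stands above the bracket's top, which holds target and isomer of the product together, and above the side product's 10.3 %. In alder the target leads, since even its floor is higher than the substrate, the isomer's 26.9 % at most and the side product's 15.3 %. My reckoning stops at that bracket for alder.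

**The forecast.** It names substrate at 48.7 % for elm, with the target “still behind the substrate”, and target at 43.8 % for alder.

**The flasks.** Elm ends with substrate leading at 48.7 %, and alder with target leading at 43.8 %. At the end of elm the catalysed road still outruns the uncatalysed one 4.0 times, the ratio it had at the start. A neighbour of elm charged with 0.0016 M of catalyst has a loss constant of 0.0306 s⁻¹, which gives 2.45 lifetimes and leaves 8.65 % of its substrate. That neighbour ends with substrate at 8.65 % and target leading at 52.9 %.

Its constants are invented; the flask was simulated.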